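**Plan**

1. Retrosynthesis: the C7 carbinol and the C5–H of the oxolane are first raised to carbonyls. The C5–ring A and C7–ring C bonds are then cut together, because both rings are the same 3,4-dimethoxyphenyl group and each sits on a carbon that can be a carbonyl of a ring-B core (C5 as lactone carbonyl, C7 as N-methoxy-N-methylamide next to aryloxy carbon C8).
2. The core is cut at the aryl ether O–C8 bond (Mitsunobu with a lactic amide) and at the C2–C3 and O1–C5 bonds of the lactone (carboxy-crotylboration of the vanillin aldehyde, then lactonisation); the C4 methyl comes from an exocyclic methylene.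
3. Forward: lactic amide, ether with vanillin, lactone ring built on the aldehyde and hydrogenated, double arylation with one aryllithium (no ring formed), lactol reduction that turns the lactone ring into the oxolane, ketone reduction.
4. Stereochemistry: C8 from methyl (R)-lactate with Mitsunobu inversion; C2 and C3 from a chiral phosphoric acid-controlled crotylboration through a closed chair transition state; C4 by hydrogenation and C5 by hydride delivery, both anti to the cis groups already present; C7 by zinc chelation to the C8 aryloxy oxygen.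

Key step: step 8

Locants follow the target: oxolane O1, C2 (ring B), C3, C4, C5 (ring A); side chain C7 (carbinol) and C8 (aryloxy carbon). Rings A and C are the 3,4-dimethoxyphenyl rings, ring B the central guaiacyl ring.

Assumption: the S phosphoric acid is taken to direct the ester-bearing boronate to the Si face of the aryl aldehyde, as it does for simple allyl- and crotylboronates; if the sense is reversed, the R acid is used.

**Route**

Step 1
Reactants: 1 methyl (R)-lactate
Product: 2 (2R)-2-hydroxy-N-methoxy-N-methylpropanamide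
Conditions: MeNH(OMe)·HCl, i-PrMgCl, THF, −20 → 0 °C; aq NH4Cl
Reagents that add atoms: N,O-dimethylhydroxylamine hydrochloride, CNOC.Cl
Why: The chloromagnesium amide of N,O-dimethylhydroxylamine converts the ester into the N-methoxy-N-methylamide (Weinreb aminolysis) while the hydroxyl is held as its magnesium alkoxide, so the R centre is not touched.

Step 2
Reactants: 2 (2R)-2-hydroxy-N-methoxy-N-methylpropanamide; 3 vanillin
Product: 4 (2S)-2-(4-formyl-2-methoxyphenoxy)-N-methoxy-N-methylpropanamide
Conditions: PPh3, DIAD, THF, 0 °C → rt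
Reagents that add atoms: none
Why: Mitsunobu etherification of the acidic phenol displaces the oxyphosphonium group of the secondary alcohol by SN2, so the R carbinol should give the S aryl ether (C8) with inversion.

Step 3
Reactants: 5 ethyl acrylate; 6 acetaldehyde
Product: 7 ethyl 3-hydroxy-2-methylidenebutanoate (racemic)
Conditions: 1,4-diazabicyclo[2.2.2]octane (DABCO, cat.), neat, rt
Reagents that add atoms: none
Why: Morita–Baylis–Hillman reaction (amine conjugate addition, aldol with acetaldehyde, amine elimination); the racemic carbinol centre is erased in step 5.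

Step 4
Reactants: 7 ethyl 3-hydroxy-2-methylidenebutanoate
Product: 8 ethyl 3-acetoxy-2-methylidenebutanoate (racemic)
Conditions: Ac2O, Et3N, 4-(dimethylamino)pyridine (DMAP, cat.), CH2Cl2, 0 °C → rt
Reagents that add atoms: acetic anhydride, CC(=O)OC(C)=O
Why: DMAP-catalysed acylation of the secondary allylic alcohol installs the leaving group for the allylic substitution.

Step 5
Reactants: 8 ethyl 3-acetoxy-2-methylidenebutanoate
Product: 9 ethyl (2E)-2-[(4,4,5,5-tetramethyl-1,3,2-dioxaborolan-2-yl)methyl]but-2-enoate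
Conditions: B2pin2, CuCl, LiCl, KOAc, DMF, rt
Reagents that add atoms: bis(pinacolato)diboron, CC1(C)OB(OC1(C)C)B1OC(C)(C)C(C)(C)O1
Why: Copper-mediated SN2′ borylation of the Morita–Baylis–Hillman acetate (boryl–copper addition at the methylidene carbon with loss of acetate) should give the trisubstituted allylboronate mainly as the E isomer, with the methyl cis to CH2B as the next step requires.

Step 6
Reactants: 4 (2S)-2-(4-formyl-2-methoxyphenoxy)-N-methoxy-N-methylpropanamide; 9 ethyl (2E)-2-[(4,4,5,5-tetramethyl-1,3,2-dioxaborolan-2-yl)methyl]but-2-enoate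
Product: 11 (2S)-N-methoxy-2-{2-methoxy-4-[(2S,3R)-3-methyl-4-methylidene-5-oxooxolan-2-yl]phenoxy}-N-methylpropanamide (cis alpha-methylene lactone), via O-boryl hydroxy ester 10 (not isolated)
Conditions: (S)-3,3′-bis(2,4,6-triisopropylphenyl)-1,1′-binaphthyl-2,2′-diyl hydrogen phosphate (10 mol%), 4 Å MS, toluene, −20 °C → rt; then pyridinium p-toluenesulfonate, 40 °C
Reagents that add atoms: none
Why: Proposed new method: the chiral phosphoric acid should activate the pinacol boronate by hydrogen bonding to a boronate oxygen (phosphoryl oxygen to the formyl hydrogen) within the closed six-membered chair transition state, where the methyl cis to CH2B lies axial so that C2 and C3 form syn (cis on the ring) and the S acid selects the Si face of the aldehyde (2S,3R), after which the borate oxygen acylates on the neighbouring ester to close the lactone under weak acid that does not ionise the benzylic C–O bond; the closest known reactions are the chiral phosphoric acid-catalysed allyl- and crotylboration of aryl aldehydes with pinacol boronates and the racemic thermal or triflic acid-catalysed 2-(alkoxycarbonyl)crotylboration–lactonisation, the C8 centre being too remote to help or hinder.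

Step 7
Reactants: 11 cis alpha-methylene lactone
Product: 12 (2S)-N-methoxy-2-{2-methoxy-4-[(2S,3R,4S)-3,4-dimethyl-5-oxooxolan-2-yl]phenoxy}-N-methylpropanamide (all-cis lactone amide)
Conditions: H2 (1 atm), Rh/Al2O3 (5 wt% Rh), EtOAc, rt
Reagents that add atoms: none
Why: Heterogeneous syn-hydrogenation of the exocyclic alkene from the face opposite the cis C3 methyl and C2 aryl groups should place the new C4 methyl on their side (4S, all-cis); rhodium on alumina is chosen to avoid hydrogenolysis of the benzylic lactone C–O bond and migration of the alkene into the ring.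

Step 8
Reactants: 12 all-cis lactone amide; 13 4-bromo-1,2-dimethoxybenzene
Product: 16 (2S,3R,4S)-1-(3,4-dimethoxyphenyl)-4-(4-{[(2S)-1-(3,4-dimethoxyphenyl)-1-oxopropan-2-yl]oxy}-3-methoxyphenyl)-4-hydroxy-2,3-dimethylbutan-1-one (open form of the C5 lactol), via 3,4-dimethoxyphenyllithium 14 (not isolated), via dilithium bis-adduct 15 (not isolated)
Conditions: 13 (2.1 equiv), n-BuLi (2.1 equiv), THF, −78 °C; then 12, THF, −78 °C; sat. aq NH4Cl, −78 °C → rt
Reagents that add atoms: none
Why: Bromine–lithium exchange gives the aryllithium, one equivalent of which adds to the lactone carbonyl (C5) to give a lithium lactolate and one to the amide carbonyl (C7) to give a five-membered N,O-lithium chelate, so the C5–ring A and C7–ring C bonds form in one operation. The closest known reactions are the addition of aryllithiums to 3,4-dimethyl-5-aryl gamma-lactones that stops at the lactol and the Weinreb ketone synthesis, here run side by side on one substrate. No ring is closed and no stereocentre is created; C2, C3, C4 and C8 are carried through unchanged. The step needs one addition per carbonyl and no deprotonation at C4 or C8; this should be secured by the low temperature, the fast addition of an unhindered aryllithium and the persistence of the lactolate and the chelate until the cold quench. The product is a ring–chain pair (gamma-hydroxy ketone and lactol 17) and is written in its open form.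

Step 9
Reactants: 16 hydroxy diketone (open form of the C5 lactol)
Product: 18 (2S)-1-(3,4-dimethoxyphenyl)-2-{4-[(2S,3R,4S,5R)-5-(3,4-dimethoxyphenyl)-3,4-dimethyloxolan-2-yl]-2-methoxyphenoxy}propan-1-one (all-cis oxolane ketone), via cyclic lactol 17 (not isolated)
Conditions: Et3SiH, BF3·OEt2, CH2Cl2, −78 °C; Et3N then aq NaHCO3 at −78 °C
Reagents that add atoms: none
Why: Ionic hydrogenation of a lactol: BF3 ionises the cyclic hemiketal to the 2-aryl oxocarbenium ion and the silane should deliver hydride to the open face opposite the three cis substituents (inside attack on the envelope that keeps the C3 methyl pseudo-equatorial), setting C5 as R with ring A cis to the methyls, while at −78 °C the C7 aryl ketone and the benzylic C–O bonds should be left alone.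

Step 10
Reactants: 18 all-cis oxolane ketone
Product: 19 (1R,2S)-1-(3,4-dimethoxyphenyl)-2-{4-[(2S,3R,4S,5R)-5-(3,4-dimethoxyphenyl)-3,4-dimethyloxolan-2-yl]-2-methoxyphenoxy}propan-1-ol (target)
Conditions: Zn(BH4)2, Et2O, −20 → 0 °C; aq NH4Cl
Reagents that add atoms: none
Why: Chelation-controlled reduction (Cram chelate model): zinc bridges the ketone oxygen and the C8 aryloxy oxygen, helped by the ortho methoxy group of ring B, and hydride enters from the side of the C8 hydrogen, which should give the 7R,8S (erythro) alcohol.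

**Compound list**

1 | methyl (R)-lactate | C[C@@H](O)C(=O)OC | starting material
2 | (2R)-2-hydroxy-N-methoxy-N-methylpropanamide | C[C@@H](O)C(=O)N(C)OC | intermediate
3 | vanillin (4-hydroxy-3-methoxybenzaldehyde) | COc1cc(C=O)ccc1O | starting material
4 | (2S)-2-(4-formyl-2-methoxyphenoxy)-N-methoxy-N-methylpropanamide | CON(C)C(=O)[C@H](C)Oc1ccc(C=O)cc1OC | intermediate
5 | ethyl acrylate | C=CC(=O)OCC | starting material
6 | acetaldehyde | CC=O | starting material
7 | ethyl 3-hydroxy-2-methylidenebutanoate (racemic) | CCOC(=O)C(=C)C(C)O | intermediate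
8 | ethyl 3-acetoxy-2-methylidenebutanoate (racemic) | CCOC(=O)C(=C)C(C)OC(C)=O | intermediate
9 | ethyl (2E)-2-[(4,4,5,5-tetramethyl-1,3,2-dioxaborolan-2-yl)methyl]but-2-enoate | C/C=C(/C(=O)OCC)CB1OC(C)(C)C(C)(C)O1 | intermediate
10 | ethyl (3R,4S)-4-(3-methoxy-4-{[(2S)-1-[methoxy(methyl)amino]-1-oxopropan-2-yl]oxy}phenyl)-3-methyl-2-methylidene-4-[(4,4,5,5-tetramethyl-1,3,2-dioxaborolan-2-yl)oxy]butanoate (O-boryl hydroxy ester, not isolated) | CON(C)C(=O)[C@H](C)Oc1ccc(cc1OC)[C@@H](OB2OC(C)(C)C(C)(C)O2)[C@H](C)C(=C)C(=O)OCC | intermediate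
11 | (2S)-N-methoxy-2-{2-methoxy-4-[(2S,3R)-3-methyl-4-methylidene-5-oxooxolan-2-yl]phenoxy}-N-methylpropanamide | CON(C)C(=O)[C@H](C)Oc1ccc(cc1OC)[C@H]1OC(=O)C(=C)[C@H]1C | intermediate
12 | (2S)-N-methoxy-2-{2-methoxy-4-[(2S,3R,4S)-3,4-dimethyl-5-oxooxolan-2-yl]phenoxy}-N-methylpropanamide | CON(C)C(=O)[C@H](C)Oc1ccc(cc1OC)[C@H]1OC(=O)[C@@H](C)[C@H]1C | intermediate
13 | 4-bromo-1,2-dimethoxybenzene | COc1ccc(Br)cc1OC | starting material
14 | 3,4-dimethoxyphenyllithium (not isolated) | [Li]c1ccc(OC)c(OC)c1 | intermediate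
15 | dilithium bis-adduct: lithium lactolate at C5 and lithium N,O-hemiaminal at C7, new tetrahedral centres undefined (not isolated) | COc1ccc(cc1OC)C(O[Li])(N(C)OC)[C@H](C)Oc1ccc(cc1OC)[C@H]1OC(O[Li])(c2ccc(OC)c(OC)c2)[C@@H](C)[C@H]1C | intermediate
16 | (2S,3R,4S)-1-(3,4-dimethoxyphenyl)-4-(4-{[(2S)-1-(3,4-dimethoxyphenyl)-1-oxopropan-2-yl]oxy}-3-methoxyphenyl)-4-hydroxy-2,3-dimethylbutan-1-one | COc1ccc(C(=O)[C@H](C)Oc2ccc(cc2OC)[C@@H](O)[C@H](C)[C@H](C)C(=O)c2ccc(OC)c(OC)c2)cc1OC | intermediate
17 | (2S)-1-(3,4-dimethoxyphenyl)-2-{4-[(2S,3R,4S)-5-(3,4-dimethoxyphenyl)-5-hydroxy-3,4-dimethyloxolan-2-yl]-2-methoxyphenoxy}propan-1-one (cyclic lactol, C5 undefined, not isolated) | COc1ccc(C(=O)[C@H](C)Oc2ccc(cc2OC)[C@H]2OC(O)(c3ccc(OC)c(OC)c3)[C@@H](C)[C@H]2C)cc1OC | intermediate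
18 | (2S)-1-(3,4-dimethoxyphenyl)-2-{4-[(2S,3R,4S,5R)-5-(3,4-dimethoxyphenyl)-3,4-dimethyloxolan-2-yl]-2-methoxyphenoxy}propan-1-one | COc1ccc(C(=O)[C@H](C)Oc2ccc(cc2OC)[C@H]2O[C@@H](c3ccc(OC)c(OC)c3)[C@@H](C)[C@H]2C)cc1OC | intermediate
19 | (1R,2S)-1-(3,4-dimethoxyphenyl)-2-{4-[(2S,3R,4S,5R)-5-(3,4-dimethoxyphenyl)-3,4-dimethyloxolan-2-yl]-2-methoxyphenoxy}propan-1-ol | COc1ccc([C@@H](O)[C@H](C)Oc2ccc([C@H]3O[C@@H](c4ccc(OC)c(OC)c4)[C@@H](C)[C@H]3C)cc2OC)cc1OC | target

**Count**

Total steps: 10. Longest linear sequence: 8 steps (steps 3 to 10, from ethyl acrylate).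

**Steps most likely to fail**

1. Step 6. What may go wrong: slow turnover and weak enantiofacial discrimination, because the ester-bearing boronate is a poorer nucleophile than a plain crotylboronate and the amide carbonyl can compete for the acid; acid-induced E/Z isomerisation of the boronate would also erode the cis relationship.
Fallback (known chemistry, reagent control; sets out from 3, uses 2, returns at 12): vanillin 3 would be silylated (i-Pr3SiCl, imidazole, DMF) to 3-methoxy-4-[(triisopropylsilyl)oxy]benzaldehyde F1. This would be treated with (Z)-crotyldiisopinocampheylborane made from (+)-alpha-pinene (THF, −78 °C; NaOH, H2O2) to give the syn homoallylic alcohol F2. Hydroboration (9-BBN; NaBO3) to the 1,4-diol F3 and oxidative lactonisation (2,2,6,6-tetramethylpiperidin-1-oxyl, PhI(OAc)2) would give the cis 4-methyl-5-aryl lactone F4. Its lithium enolate (LiN(i-Pr)2, THF, −78 °C) would be aminomethylated with dimethylmethylideneammonium iodide to the aminomethyl lactone F5, which on N-methylation and elimination (MeI; DBU) gives the alpha-methylene lactone F6. Hydrogenation as in step 7 (H2, Rh/Al2O3) would give the all-cis silyl lactone F7, desilylation (Bu4NF, AcOH, THF) the phenol lactone F8, and Mitsunobu etherification of F8 with 2 (PPh3, DIAD) rejoins the route at 12.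

2. Step 8. What may go wrong: proton abstraction at C4 or C8 by the aryllithium in place of addition (epimerisation, unreacted carbonyl), or opening of the lactolate to the ketone followed by a second aryl addition.
Fallback (sets out from 12, returns at 16): the lactone of 12 would be opened with Me2AlN(OMe)Me (from AlMe3 and MeNH(OMe)·HCl, CH2Cl2, 0 °C) to the hydroxy bis(N-methoxy-N-methylamide) F9, silylated at once (Et3SiOTf, 2,6-lutidine, −78 °C) to the triethylsilyl ether F10 before it can relactonise. Two equivalents of 14 would then add to two chelating amides, whose alpha protons are less acidic than those of the lactone and whose adducts cannot open to a ketone, to give the silyl-protected diketone F11. HF·pyridine (THF, 0 °C) would release 16.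

3. Step 9. What may go wrong: hydride delivery to the face that carries the three substituents (an adjacent alkyl group can steer small nucleophiles to its own face of five-membered oxocarbenium ions), ionisation of the benzylic C2–O bond by BF3 with epimerisation, or silane reduction of the C7 ketone.
Fallback (sets out from 16, returns at 18): 16 would be dehydrated through lactol 17 (pyridinium p-toluenesulfonate, toluene, 4 Å MS, 60 °C) to the cyclic enol ether, the 2,3-dihydrofuran F12. Hydrogenation (H2, Rh/Al2O3, EtOAc) from the face opposite the C2 aryl and C3 methyl groups then adds both hydrogens anti to them, which places the C4 methyl and the C5 aryl group cis to the existing groups and gives 18 without a Lewis acid.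

**Further compounds**

F1 | step 6 | 3-methoxy-4-[(triisopropylsilyl)oxy]benzaldehyde | COc1cc(C=O)ccc1O[Si](C(C)C)(C(C)C)C(C)C
F2 | step 6 | (1S,2R)-1-{3-methoxy-4-[(triisopropylsilyl)oxy]phenyl}-2-methylbut-3-en-1-ol | COc1cc(ccc1O[Si](C(C)C)(C(C)C)C(C)C)[C@@H](O)[C@H](C)C=C
F3 | step 6 | (1S,2R)-1-{3-methoxy-4-[(triisopropylsilyl)oxy]phenyl}-2-methylbutane-1,4-diol | COc1cc(ccc1O[Si](C(C)C)(C(C)C)C(C)C)[C@@H](O)[C@H](C)CCO
F4 | step 6 | (4R,5S)-5-{3-methoxy-4-[(triisopropylsilyl)oxy]phenyl}-4-methyloxolan-2-one | COc1cc(ccc1O[Si](C(C)C)(C(C)C)C(C)C)[C@H]1OC(=O)C[C@H]1C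
F5 | step 6 | (4R,5S)-3-[(dimethylamino)methyl]-5-{3-methoxy-4-[(triisopropylsilyl)oxy]phenyl}-4-methyloxolan-2-one (C3 undefined) | COc1cc(ccc1O[Si](C(C)C)(C(C)C)C(C)C)[C@H]1OC(=O)C(CN(C)C)[C@H]1C
F6 | step 6 | (4R,5S)-5-{3-methoxy-4-[(triisopropylsilyl)oxy]phenyl}-4-methyl-3-methylideneoxolan-2-one | COc1cc(ccc1O[Si](C(C)C)(C(C)C)C(C)C)[C@H]1OC(=O)C(=C)[C@H]1C
F7 | step 6 | (3S,4R,5S)-5-{3-methoxy-4-[(triisopropylsilyl)oxy]phenyl}-3,4-dimethyloxolan-2-one | COc1cc(ccc1O[Si](C(C)C)(C(C)C)C(C)C)[C@H]1OC(=O)[C@@H](C)[C@H]1C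
F8 | step 6 | (3S,4R,5S)-5-(4-hydroxy-3-methoxyphenyl)-3,4-dimethyloxolan-2-one | COc1cc(ccc1O)[C@H]1OC(=O)[C@@H](C)[C@H]1C
F9 | step 8 | (2S,3R,4S)-4-hydroxy-N-methoxy-4-(3-methoxy-4-{[(2S)-1-[methoxy(methyl)amino]-1-oxopropan-2-yl]oxy}phenyl)-N,2,3-trimethylbutanamide | CON(C)C(=O)[C@H](C)Oc1ccc(cc1OC)[C@@H](O)[C@H](C)[C@H](C)C(=O)N(C)OC
F10 | step 8 | (2S,3R,4S)-N-methoxy-4-(3-methoxy-4-{[(2S)-1-[methoxy(methyl)amino]-1-oxopropan-2-yl]oxy}phenyl)-N,2,3-trimethyl-4-[(triethylsilyl)oxy]butanamide | CON(C)C(=O)[C@H](C)Oc1ccc(cc1OC)[C@@H](O[Si](CC)(CC)CC)[C@H](C)[C@H](C)C(=O)N(C)OC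
F11 | step 8 | (2S,3R,4S)-1-(3,4-dimethoxyphenyl)-4-(4-{[(2S)-1-(3,4-dimethoxyphenyl)-1-oxopropan-2-yl]oxy}-3-methoxyphenyl)-2,3-dimethyl-4-[(triethylsilyl)oxy]butan-1-one | COc1ccc(C(=O)[C@H](C)Oc2ccc(cc2OC)[C@@H](O[Si](CC)(CC)CC)[C@H](C)[C@H](C)C(=O)c2ccc(OC)c(OC)c2)cc1OC
F12 | step 9 | (2S)-1-(3,4-dimethoxyphenyl)-2-{4-[(2S,3R)-5-(3,4-dimethoxyphenyl)-3,4-dimethyl-2,3-dihydrofuran-2-yl]-2-methoxyphenoxy}propan-1-one | COc1ccc(C(=O)[C@H](C)Oc2ccc(cc2OC)[C@H]2OC(c3ccc(OC)c(OC)c3)=C(C)[C@H]2C)cc1OC
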